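The earlier runs and the new flask are calculated with constants of no real substance; noise was put on by code.

Take the easy step first: starting material is the limiting reagent in both runs,  so we follow its decay and replace each curve by one exponential, its mean. This is an approximation whose error we must check: in the epsilon run c(coupling partner) falls from 375 mM to 312 mM by the last reading.

| flask | starting material | coupling partner | time |
|---|---|---|---|
| epsilon | 150 mM | 375 mM |  |
| alpha | 150 mM | 1100 mM |  |
| theta | 60.0 mM | 285 mM | 5.3 min |

| run | time / min | [target] / mM |
|---|---|---|
| epsilon run | 0.40 | 6.3 |
| epsilon run | 1.2 | 17.4 |
| epsilon run | 2.3 | 31.1 |
| epsilon run | 3.7 | 47.2 |
| epsilon run | 5.3 | 63.5 |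
| alpha run | 0.40 | 8.7 |
| alpha run | 1.2 | 24.4 |
| alpha run | 2.3 | 43.1 |
| alpha run | 3.7 | 63.0 |
| alpha run | 5.3 | 82.0 |

(each reading ± 0.4 mM)

- Overall: starting material + coupling partner -> target.
- Constant volume, constant temperature.
- The analysis sees a species whether free or bound.
- "The second partner" is coupling partner.
- An order is taken over about fifteen percent of the charge, up and down.

- how the opening rate goes with [coupling partner] round the charge of the epsilon run: the exponent of the rate at two percent of starting material gone to target
- target in the theta run at 5.3 min, as a share of the starting material charged
- which of these the readings show (the substrate pairs with itself / the second partner is lost in pairs / the product binds the second partner / the second partner is lost by itself / two substrates go astray together)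

The mean specific rate k̄ of a stretch is the constant of the exponential that joins the stretch's two ends, with c(starting material) taken as charge less c(target):

k̄ = ln[c(starting material) at the start of the stretch / c(starting material) at its end] / elapsed time

Over the whole epsilon run this mean specific rate is 0.104 min⁻¹, and over the alpha run it is 0.149 min⁻¹. Together they give a mean order in partner of 0.337 between the two charges.

To check the error of the mean, we read k̄ on the last leg of the epsilon run: 0.108 min⁻¹, with a scatter of 0.00409 min⁻¹. That leg has c(coupling partner) near 320 mM, and its starting material has thinned towards the theta charge.

Our bracket for the theta run is as follows.

From above, the alpha constant: 54.7 %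

From below, the leg scaled at order one to a partner of 255 mM, the theta charge less half the starting material charged: 36.6 %

Our own point lets less partner and thinner substrate cancel, which keeps the leg's constant: 43.6 %

The forecast gives 0.45, 41 % and "the substrate pairs with itself", on the ground that “reactivity per substrate improves as substrate thins”. Its share lies inside the bracket, lower than our point.

    starting material + coupling partner ⇌ intermediate, settled at all times (17.60 M⁻¹)
    starting material + coupling partner → target (2.856 M⁻¹ min⁻¹)
    2 starting material ⇌ idle substrate dimer, settled at all times (52.00 M⁻¹)

The theta run gives 45.3 %, inside the bracket and above our 43.6 %; the order is 0.57, and the readings show that the substrate pairs with itself. The joining of two starting material to idle substrate dimer moves the readings by 15 scatter units, root mean square. Turned back into a mean specific rate, the theta share is 0.114 min⁻¹, higher than the epsilon run's 0.104 min⁻¹ on a smaller partner charge, and lower than the alpha run's 0.149 min⁻¹.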